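Ring A is disconnected as a [3+3] annulation (labdane numbering). The unfunctionalised C1–C2–C3 chain is cut out as a propane-1,3-diyl linchpin between C10 and C4, which flank C5 and are each α to a carbonyl: the C9 ketone of ring B and the C19 ester. The key step is a one-pot double enolate alkylation of a monocyclic ring-B keto ester with 1-chloro-3-iodopropane. It forms C1–C10 (the quaternary centre) and C3–C4 and closes the trans-decalin. In the precursor, C8 is blocked as a butylthiomethylene group, which forces enolisation to C10 and later becomes C17; C9 then receives the side chain by alkylative carbonyl transposition.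

Key step: step 6

Remark: all compounds are described with labdane atom numbers (C1–C10 decalin, C11–C16 side chain, C17 on C8, C18/C19 on C4 with C19 the carboxyl carbon, C20 on C10), α/β refer to the usual drawing with the C10 methyl β, and epimer mixtures at centres that are enolised later (C10 in 7–11, C4 in 14) and the E geometry assumed for 11 are immaterial.

Step 1
Reactants: 1 2-methylcyclohex-2-en-1-one
Product: 2 (S)-2-methylcyclohex-2-en-1-ol
Conditions: (R)-2-methyl-CBS-oxazaborolidine (10 mol %), BH3·SMe2 (0.6 equiv), THF, −20 °C; MeOH
Reagents that add atoms: none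
Why: Corey–Bakshi–Shibata reduction, in which the catalyst enantiomer is chosen (R by the usual model, with the trisubstituted vinyl flank as the large group) so that hydride is delivered to the carbonyl face that gives the S carbinol.

Step 2
Reactants: 2 (S)-2-methylcyclohex-2-en-1-ol; 3 trimethyl orthoacetate
Product: 4 methyl 2-[(1S)-2-methylcyclohex-2-en-1-yl]acetate
Conditions: MeC(OMe)3 (6 equiv), EtCO2H (5 mol %), 135 °C, sealed tube
Reagents that add atoms: trimethyl orthoacetate (3), CC(OC)(OC)OC
Why: Johnson–Claisen rearrangement, whose suprafacial [3,3] shift forms the C5–C4 bond on the ring face that carried the C–O bond, so the carbinol chirality is transferred to C5 and the alkene moves to C9=C10.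

Step 3
Reactants: 4 methyl 2-[(1S)-2-methylcyclohex-2-en-1-yl]acetate; 5 N-methylmorpholine N-oxide
Product: 7 methyl 2-[(1S)-2-methyl-3-oxocyclohexyl]acetate, via dialkylborane 6 (not isolated)
Conditions: BH3·SMe2 (0.55 equiv), THF, 0 → 23 °C; then N-methylmorpholine N-oxide (6 equiv), (n-Pr)4N[RuO4] (5 mol %), 4 Å MS, CH2Cl2, 23 °C
Reagents that add atoms: N-methylmorpholine N-oxide (5), C[N+]1([O-])CCOCC1; borane–dimethyl sulfide (boron of 6 only), [BH3-][S+](C)C
Why: Hydroboration puts boron on the less substituted alkene carbon (C9) faster than the ester is reduced, and one-pot amine-oxide/perruthenate oxidation of the organoborane (Ley–Griffith type) should give the C9 ketone; the C10 methine formed here is enolised later.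

Step 4
Reactants: 7 methyl 2-[(1S)-2-methyl-3-oxocyclohexyl]acetate; 8 methyl formate
Product: 9 methyl 2-[(1S,4Z)-4-(hydroxymethylidene)-2-methyl-3-oxocyclohexyl]acetate
Conditions: NaOMe (2 equiv), HCO2Me (5 equiv), THF, 0 → 23 °C; aq. HCl
Reagents that add atoms: methyl formate (8), COC=O
Why: Claisen-type formylation should go at the C8 methylene, the only α-position whose formyl product is drained as a stable enolate, while the ester α-CH2 is far less acidic.

Step 5
Reactants: 9 methyl 2-[(1S,4Z)-4-(hydroxymethylidene)-2-methyl-3-oxocyclohexyl]acetate; 10 1-butanethiol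
Product: 11 methyl 2-[(1S,4E)-4-[(butylsulfanyl)methylidene]-2-methyl-3-oxocyclohexyl]acetate
Conditions: n-BuSH (1.2 equiv), TsOH·H2O (5 mol %), benzene, reflux (Dean–Stark)
Reagents that add atoms: 1-butanethiol (10), CCCCS
Why: Acid-catalysed condensation to the vinylogous thioester (the classical n-butylthiomethylene blocking group) removes all acidity at C8 and stores C17 at the aldehyde oxidation level.

Step 6
Reactants: 11 methyl 2-[(1S,4E)-4-[(butylsulfanyl)methylidene]-2-methyl-3-oxocyclohexyl]acetate; 12 1-chloro-3-iodopropane
Product: 14 trans-decalin keto ester (C9 ketone; C8 butylthiomethylene; C4–H ester), via chloropropyl ketone 13 (not isolated)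
Conditions: KN(SiMe3)2 (1.05 equiv), THF, −78 → 0 °C; ICH2CH2CH2Cl (1.05 equiv), −78 → 0 °C; then KN(SiMe3)2 (1.2 equiv), DMPU, −78 → 23 °C
Reagents that add atoms: 1-chloro-3-iodopropane (12), ClCCCI
Why: One equivalent of KN(SiMe3)2 should give, after proton equilibration, the cross-conjugated potassium enolate at C10 (C8 is blocked and the ester α-hydrogens are about five pKa units less acidic), which attacks the iodide terminus of the linchpin by SN2 and forges C1–C10 with the quaternary centre; the second equivalent of base then finds only the ester α-CH2, and the C4 enolate displaces the chloride to forge C3–C4. The closest known reaction types are the α'-alkylation of n-butylthiomethylene-blocked cyclohexanones to quaternary centres and the cycloalkylation of ester enolates with α,ω-dihalides. Ring A is closed in a 6-exo-tet mode with the enolate double bond exocyclic to the new ring. C10 is controlled by the C5 stereocentre: allylic 1,2-strain with the C10 methyl holds the C5 side chain pseudoaxial in the enolate and the electrophile enters on the opposite face, which places C1 trans to C4 and so gives the trans-decalin with the 10β-methyl. C4 is formed as an epimerisable ester methine (either epimer serves) and is fixed in step 7. The step needs ketone-before-ester enolisation and iodide-before-chloride displacement, which are secured by the blocked C8, the acidity gap, the leaving-group gap and the intramolecularity of the second displacement.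

Step 7
Reactants: 14 trans-decalin keto ester; 15 iodomethane
Product: 16 C4-methylated keto ester (4α-CH3; 4β-CO2CH3)
Conditions: LiN(i-Pr)2 (1.3 equiv), THF, −78 °C; MeI (3 equiv), −78 → 0 °C
Reagents that add atoms: iodomethane (15), CI
Why: Alkylation of the exocyclic lithium ester enolate (the ketone has no α-hydrogen), in which the axial 10β-methyl shields the β-face so that iodomethane should enter from the equatorial α-face and leave the ester axial (4β), the usual outcome for C4 ester enolates of 10-methyl-trans-decalins.

Step 8
Reactants: 16 C4-methylated keto ester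
Product: 17 keto acid (4β-CO2H)
Conditions: LiI (10 equiv), 2,4,6-collidine, 170 °C; aq. HCl
Reagents that add atoms: none
Why: SN2 demethylation by iodide at the unhindered O-methyl carbon cleaves the axial neopentyl-type ester that resists saponification, and the acid then travels as its inert carboxylate through steps 9 and 10.

Step 9
Reactants: 17 keto acid; 18 allylmagnesium bromide
Product: 20 enal acid (C8=C9; C17 aldehyde; C9 allyl), via tertiary alcohol 19 (not isolated)
Conditions: CH2=CHCH2MgBr (3 equiv), THF, −78 → 0 °C; then 1 M HCl, THF, 0 → 23 °C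
Reagents that add atoms: allylmagnesium bromide (18), C=CC[Mg]Br; water, O
Why: 1,2-Addition of the allyl Grignard reagent to the C9 ketone followed by acid hydrolysis of the vinylogous thioester through the sulfur-stabilised allyl cation (alkylative 1,3-carbonyl transposition) should move the carbonyl to C17 and leave the tetrasubstituted C8=C9 alkene.

Step 10
Reactants: 20 enal acid
Product: 22 aldehyde acid (8α-CHO; 9β-allyl), via aldehyde epimer mixture 21 (not isolated)
Conditions: Li (5 equiv), NH3(l)/THF, −78 °C; NH4Cl; then NaOMe (3 equiv), MeOH, 23 °C; aq. HCl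
Reagents that add atoms: none
Why: Birch-type dissolving-metal conjugate reduction protonates the β-carbon C9 axially on the α-face, anti to the 10β-methyl, which puts the allyl chain equatorial (9β), and base equilibration of the epimerisable C8 aldehyde should then give the equatorial 8α-CHO; the isolated alkene and the carboxylate are not reduced.

Step 11
Reactants: 22 aldehyde acid; 23 α-methylene-γ-butyrolactone
Product: 24 (12E)-alkylidene lactone aldehyde acid
Conditions: second-generation Hoveyda–Grubbs catalyst (5 mol %), α-methylene-γ-butyrolactone (5 equiv), 2,6-dichloro-1,4-benzoquinone (10 mol %), CH2Cl2, 40 °C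
Reagents that add atoms: α-methylene-γ-butyrolactone (23), C=C1CCOC1=O
Why: Olefin cross-metathesis of the terminal alkene with the 1,1-disubstituted lactone in excess is driven by loss of ethylene, the benzoquinone suppresses ruthenium hydride isomerisation, and aldehyde and acid are tolerated.

Step 12
Reactants: 24 (12E)-alkylidene lactone aldehyde acid
Product: 25 butenolide aldehyde acid (C13=C14)
Conditions: RhCl3·3H2O (10 mol %), EtOH/H2O (10:1), 80 °C
Reagents that add atoms: none
Why: Rhodium hydride addition–elimination moves the exocyclic C12=C13 double bond into the ring to give the more stable endocyclic conjugated butenolide; the C8 aldehyde already has its thermodynamic configuration.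

Step 13
Reactants: 25 butenolide aldehyde acid
Product: 26 17-hydroxylabd-13-en-16,15-olid-19-oic acid (target)
Conditions: NaBH4 (1.5 equiv), MeOH, −20 → 0 °C; aq. HCl
Reagents that add atoms: none
Why: Chemoselective borohydride reduction of the aldehyde at low temperature leaves the α-substituted butenolide and the carboxylate untouched, and holding C17 as the aldehyde until now avoids oxa-Michael addition of a C17 hydroxyl to the exocyclic enoate of 24.

Compound list

1 | 2-methylcyclohex-2-en-1-one | CC1=CCCCC1=O | starting material
2 | (S)-2-methylcyclohex-2-en-1-ol | O[C@H]1CCCC=C1C | intermediate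
3 | trimethyl orthoacetate (1,1,1-trimethoxyethane) | CC(OC)(OC)OC | starting material
4 | methyl 2-[(1S)-2-methylcyclohex-2-en-1-yl]acetate | COC(=O)C[C@@H]1CCCC=C1C | intermediate
5 | N-methylmorpholine N-oxide | C[N+]1([O-])CCOCC1 | starting material
6 | bis[(3S)-3-(2-methoxy-2-oxoethyl)-2-methylcyclohexyl]borane (boron on C9; new centres not defined) | COC(=O)C[C@@H]1CCCC(BC2CCC[C@@H](CC(=O)OC)C2C)C1C | intermediate
7 | methyl 2-[(1S)-2-methyl-3-oxocyclohexyl]acetate (C9 ketone; C10 epimers) | COC(=O)C[C@@H]1CCCC(=O)C1C | intermediate
8 | methyl formate | COC=O | starting material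
9 | methyl 2-[(1S,4Z)-4-(hydroxymethylidene)-2-methyl-3-oxocyclohexyl]acetate (C10 epimers) | COC(=O)C[C@@H]1CC/C(=C/O)C(=O)C1C | intermediate
10 | 1-butanethiol | CCCCS | starting material
11 | methyl 2-[(1S,4E)-4-[(butylsulfanyl)methylidene]-2-methyl-3-oxocyclohexyl]acetate (C10 epimers) | COC(=O)C[C@@H]1CC/C(=C\SCCCC)C(=O)C1C | intermediate
12 | 1-chloro-3-iodopropane | ClCCCI | starting material
13 | methyl 2-[(1S,2S,4E)-4-[(butylsulfanyl)methylidene]-2-(3-chloropropyl)-2-methyl-3-oxocyclohexyl]acetate | COC(=O)C[C@@H]1CC/C(=C\SCCCC)C(=O)[C@@]1(C)CCCCl | intermediate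
14 | trans-decalin keto ester: 10β-CH3, 5α-H, C9 ketone, C8=C17H–S-n-Bu (E), C4 bearing H and CO2CH3 (4α-ester drawn, C4 epimers possible); methyl 6-[(E)-(butylsulfanyl)methylidene]-4a-methyl-5-oxodecahydronaphthalene-1-carboxylate | C[C@]12CCC[C@@H](C(=O)OC)[C@@H]1CC/C(=C\SCCCC)C2=O | intermediate
15 | iodomethane | CI | starting material
16 | as 14 with quaternary C4: 4α-CH3 (equatorial), 4β-CO2CH3 (axial, C19) | C[C@]12CCC[C@](C)(C(=O)OC)[C@@H]1CC/C(=C\SCCCC)C2=O | intermediate
17 | carboxylic acid of 16 (4β-CO2H) | C[C@]12CCC[C@](C)(C(=O)O)[C@@H]1CC/C(=C\SCCCC)C2=O | intermediate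
18 | allylmagnesium bromide | C=CC[Mg]Br | starting material
19 | tertiary alcohol: C9 bears OH and allyl (C9 configuration immaterial), C8=C17H–S-n-Bu retained | C[C@]12CCC[C@](C)(C(=O)O)[C@@H]1CC/C(=C\SCCCC)C2(O)CC=C | intermediate
20 | enal acid: tetrasubstituted C8=C9, C17 aldehyde on C8, allyl on C9, 4β-CO2H | C[C@]12CCC[C@](C)(C(=O)O)[C@@H]1CCC(C=O)=C2CC=C | intermediate
21 | saturated aldehyde acid, 9β-allyl (9α-H), C8 epimer mixture | C[C@]12CCC[C@](C)(C(=O)O)[C@@H]1CCC(C=O)[C@@H]2CC=C | intermediate
22 | aldehyde acid: 8α-CHO (equatorial, 8β-H), 9β-allyl (9α-H), 4β-CO2H, 10β-CH3, 5α-H | C[C@]12CCC[C@](C)(C(=O)O)[C@@H]1CC[C@@H](C=O)[C@@H]2CC=C | intermediate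
23 | α-methylene-γ-butyrolactone (3-methylideneoxolan-2-one) | C=C1CCOC1=O | starting material
24 | (12E)-17-oxolabd-12-en-16,15-olid-19-oic acid (exocyclic alkylidene lactone) | C[C@]12CCC[C@](C)(C(=O)O)[C@@H]1CC[C@@H](C=O)[C@@H]2C/C=C1\CCOC1=O | intermediate
25 | 17-oxolabd-13-en-16,15-olid-19-oic acid (endocyclic butenolide, 8α-CHO) | C[C@]12CCC[C@](C)(C(=O)O)[C@@H]1CC[C@@H](C=O)[C@@H]2CCC1=CCOC1=O | intermediate
26 | 17-hydroxylabd-13-en-16,15-olid-19-oic acid (4β-CO2H, 4α-CH3, 5α-H, 8α-CH2OH/8β-H, 9α-H, 10β-CH3) | C[C@]12CCC[C@](C)(C(=O)O)[C@@H]1CC[C@@H](CO)[C@@H]2CCC1=CCOC1=O | target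

Total step count: 13. Longest linear sequence: 13 steps (fully linear from 1).

Steps most likely to fail

Step 6. The first deprotonation may not be fully selective, so that the ester enolate is alkylated intermolecularly or the dienolate is O-alkylated. The ring-closing displacement of the chloride may be slow enough for Claisen-type oligomerisation to compete, and anti selectivity at C10 may be incomplete. The fallback sets out from 11 and comes back at 14 by making the two bonds in separate operations with a masked leaving group. The C10 potassium enolate of 11 (KN(SiMe3)2, THF) is alkylated with (3-iodopropoxy)(tert-butyl)dimethylsilane to give the silyl ether F1. Bu4NF then frees the primary alcohol F2, MeSO2Cl/Et3N converts it into the mesylate F3, and KN(SiMe3)2/DMPU closes ring A to 14.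

Step 10. Protonation of C9 may occur partly from the β-face, or electron transfer may over-reduce the aldehyde or couple two radical anions. The fallback sets out from 20 and comes back at 22 by replacing electron transfer with hydride conjugate addition. Stryker's reagent [(Ph3P)CuH]6 in wet THF (in excess, since the acid consumes one hydride) should deliver hydride to C9 from the exposed α-face, and water protonates the copper enolate. The crude aldehyde is equilibrated with NaOMe/MeOH to 22; no new compound is made on this path (F0).

Step 11. The ruthenium carbene may turn over poorly with the 1,1-disubstituted electron-poor partner, 22 may homodimerise, or the allyl double bond may migrate before metathesis. The fallback sets out from 22 and comes back at 26 by building the C12=C13 bond by carbonyl olefination. NaBH4 reduces 22 to the hydroxy acid F4. Ozonolysis (O3, then Me2S) gives the C12 aldehyde F5, which exists largely as its six-membered lactol with the C17 hydroxyl. Wittig olefination with excess α-(triphenylphosphoranylidene)-γ-butyrolactone in hot toluene gives the hydroxy alkylidene lactone F6, and rhodium hydride isomerisation as in step 12 then gives 26.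

Further compounds

F1 | step 6 | methyl 2-[(1S,2S,4E)-4-[(butylsulfanyl)methylidene]-2-[3-(tert-butyldimethylsilyloxy)propyl]-2-methyl-3-oxocyclohexyl]acetate | COC(=O)C[C@@H]1CC/C(=C\SCCCC)C(=O)[C@@]1(C)CCCO[Si](C)(C)C(C)(C)C
F2 | step 6 | methyl 2-[(1S,2S,4E)-4-[(butylsulfanyl)methylidene]-2-(3-hydroxypropyl)-2-methyl-3-oxocyclohexyl]acetate | COC(=O)C[C@@H]1CC/C(=C\SCCCC)C(=O)[C@@]1(C)CCCO
F3 | step 6 | methyl 2-[(1S,2S,4E)-4-[(butylsulfanyl)methylidene]-2-[3-(methanesulfonyloxy)propyl]-2-methyl-3-oxocyclohexyl]acetate | COC(=O)C[C@@H]1CC/C(=C\SCCCC)C(=O)[C@@]1(C)CCCOS(C)(=O)=O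
F0 | step 10 | none | none
F4 | step 11 | hydroxy acid: 8α-CH2OH, 9β-allyl, 4β-CO2H trans-decalin | C[C@]12CCC[C@](C)(C(=O)O)[C@@H]1CC[C@@H](CO)[C@@H]2CC=C
F5 | step 11 | C12 aldehyde of F4 (9β-CH2CHO; in equilibrium with the lactol to the C17 hydroxyl) | C[C@]12CCC[C@](C)(C(=O)O)[C@@H]1CC[C@@H](CO)[C@@H]2CC=O
F6 | step 11 | (12E)-17-hydroxylabd-12-en-16,15-olid-19-oic acid | C[C@]12CCC[C@](C)(C(=O)O)[C@@H]1CC[C@@H](CO)[C@@H]2C/C=C1\CCOC1=O
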